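**Strategy.** The cyclohexenone ring is cut at C4–C5 and C6–C1. Its C1–C4 segment, oxygenated at both ends (C1 ketone, C4 carbinol) and carrying C7 on C2, is a latent 3-substituted 2-silyloxyfuran; C5–C6 come from an (E)-β-isopropyl enoyl oxazolidinone. One copper–bis(oxazoline)-catalysed operation closes the carbocycle, forms both ring bonds and sets C4, C5 and C6. Collapse of the oxygen bridge then unveils the C1 enone with the C4 oxygen already silylated. The C6 acyl handle is later replaced by the epoxyangelate oxygen and C4 is angeloylated. The precursor pair is furan 6 and imide 10.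

Key step: step 5

Assumption: the triethylsilyl group freed when the bridge opens is taken up by the C4 alkoxide; any free C4 alcohol in the crude product would be converted into the same compound 12 with TESCl/imidazole.

Design remark: the furan oxygen carries triethylsilyl and C7 carries TBS, so the silyl group that lands on the C4 oxygen is the more labile one and can be removed first; the (S,S) ligand is the enantiomer that leads to the target configuration.

Step 1
Reactants: 1 furan-3-ylmethanol
Product: 2 tert-butyl(furan-3-ylmethoxy)dimethylsilane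
Conditions: TBSCl, imidazole, DMF, 0 °C to rt
Reagents that add atoms: tert-butyldimethylsilyl chloride, CC(C)(C)[Si](C)(C)Cl
Why: Imidazole-promoted silylation of a primary alcohol (silyl ether formation); no stereocentre is involved.

Step 2
Reactants: 2 tert-butyl(furan-3-ylmethoxy)dimethylsilane
Product: 5 3-{[(tert-butyldimethylsilyl)oxy]methyl}furan-2(5H)-one, via 2-lithiofuran 3 (not isolated), via dimethyl furylboronate 4 (not isolated)
Conditions: n-BuLi, THF (no HMPA), −78 to −40 °C; B(OMe)3, −78 °C to rt; then AcOH, 30% H2O2, 0 °C to rt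
Reagents that add atoms: hydrogen peroxide, OO
Why: The silyloxymethyl oxygen should steer deprotonation to the adjacent C2 (directed lithiation, kept cold and HMPA-free so that a 1,4 O-to-C silyl shift does not set in), and borate trapping followed by boronate oxidation gives the 2-hydroxyfuran, which rests as the butenolide; either double-bond isomer gives the same furan in step 3.

Step 3
Reactants: 5 3-{[(tert-butyldimethylsilyl)oxy]methyl}furan-2(5H)-one
Product: 6 3-{[(tert-butyldimethylsilyl)oxy]methyl}-2-(triethylsilyloxy)furan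
Conditions: TESOTf, Et3N, CH2Cl2, 0 °C; used after filtration through basic alumina
Reagents that add atoms: triethylsilyl trifluoromethanesulfonate, CC[Si](CC)(CC)OS(=O)(=O)C(F)(F)F
Why: Soft enolisation of a butenolide with a silyl triflate and an amine (silyl dienol ether formation) gives the aromatic 2-silyloxyfuran.

Step 4
Reactants: 7 (E)-4-methylpent-2-enoic acid; 8 oxazolidin-2-one
Product: 10 (E)-3-(4-methylpent-2-enoyl)oxazolidin-2-one, via mixed pivalic anhydride 9 (not isolated)
Conditions: pivaloyl chloride, Et3N, THF, −20 °C; then LiCl, 8, rt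
Reagents that add atoms: none
Why: One-pot N-acylation of the oxazolidinone through the pivalic mixed anhydride (mixed-anhydride acylation with LiCl/amine), which leaves the E alkene untouched.

Step 5
Reactants: 6 3-{[(tert-butyldimethylsilyl)oxy]methyl}-2-(triethylsilyloxy)furan; 10 (E)-3-(4-methylpent-2-enoyl)oxazolidin-2-one
Product: 12 (4S,5S,6S)-2-{[(tert-butyldimethylsilyl)oxy]methyl}-5-isopropyl-6-(2-oxooxazolidine-3-carbonyl)-4-(triethylsilyloxy)cyclohex-2-en-1-one (4,5-cis, 5,6-trans), via oxabicyclic silyl ketal 11 (not isolated)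
Conditions: Cu(SbF6)2·(S,S)-tBu-box (10 mol %, from CuCl2, AgSbF6 and 2,2'-(propane-2,2-diyl)bis[(4S)-4-tert-butyl-4,5-dihydrooxazole]), CH2Cl2, −40 to 0 °C, no protic additive; pH 7 buffer work-up
Reagents that add atoms: none
Why: The imide binds divalent copper through both carbonyls in a square-planar s-cis complex whose lower face is blocked by a tert-butyl group of the (S,S) ligand, so the furan adds to the Cα-Re/Cβ-Si face, its nucleophilic C5 bonding to the isopropyl-bearing β carbon (C4–C5) and its silyloxy carbon to the α carbon (C6–C1), either in one asynchronous event or as Mukaiyama–Michael addition followed by closure of the copper enolate onto the silyloxyfuranium carbon; the strained bridgehead silyl ketal 11 then breaks its C1–O bridge bond and the silyl group passes to the released C4 alkoxide. The closest known reaction types are copper–bis(oxazoline) Diels–Alder reactions of enoyl oxazolidinones, copper–bis(oxazoline) additions of 2-silyloxyfurans to the same acceptors, and Diels–Alder/ring-opening of 2-silyloxyfurans to 4-oxygenated cyclohexenones. The six-membered carbocycle closes as an endo [4+2] cycloaddition (a 6-exo-trig attack of the enolate on the oxocarbenium carbon if the course is stepwise). C5 is set by the ligand-controlled face of the acceptor, C6 by the E geometry of the alkene in a suprafacial addition (acyl trans to isopropyl, also the stable arrangement of this epimerisable centre), and C4 by the endo transition state, which leaves isopropyl exo and therefore cis to the bridge oxygen. The step needs regioselectivity, endo selectivity and ring closure in preference to plain conjugate addition: the donor oxygen makes furan C5 the nucleophilic terminus, the two-point-bound imide holds the acceptor under the ligand, and the non-nucleophilic counter-ion with no proton source leaves the zwitterion nothing to do but close.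

Step 6
Reactants: 12 (4S,5S,6S)-β-keto imide
Product: 13 prop-2-en-1-yl (1S,5S,6S)-3-{[(tert-butyldimethylsilyl)oxy]methyl}-6-isopropyl-2-oxo-5-(triethylsilyloxy)cyclohex-3-ene-1-carboxylate
Conditions: allyl alcohol (10 equiv), DMAP (0.3 equiv), toluene, 80 °C
Reagents that add atoms: allyl alcohol, C=CCO
Why: Transesterification of a β-keto acyl compound, in which the oxazolidinone (a better leaving group than an alkoxide) is exchanged for allyl alcohol by way of an acyl ketene or addition–elimination; the C6 centre stays or equilibrates trans to isopropyl and is erased in step 7.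

Step 7
Reactants: 13 allyl β-keto ester
Product: 15 (4S,5R)-2-{[(tert-butyldimethylsilyl)oxy]methyl}-5-isopropyl-4-(triethylsilyloxy)cyclohex-2-en-1-one, via β-keto acid 14 (not isolated)
Conditions: Pd(PPh3)4 (5 mol %), morpholine, THF, rt
Reagents that add atoms: none
Why: Tsuji deallylation: zerovalent palladium ionises the allyl ester, morpholine takes the allyl group, and the β-keto acid loses CO2 under neutral conditions that spare both silyl ethers and the enone.

Step 8
Reactants: 15 (4S,5R)-ketone
Product: 17 (4R,5S,6S)-2-{[(tert-butyldimethylsilyl)oxy]methyl}-6-hydroxy-5-isopropyl-4-(triethylsilyloxy)cyclohex-2-en-1-one, via potassium dienolate 16 (not isolated)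
Conditions: KN(SiMe3)2, THF, −78 °C; 2-(phenylsulfonyl)-3-phenyloxaziridine, −78 °C; AcOH quench
Reagents that add atoms: trans-2-(phenylsulfonyl)-3-phenyloxaziridine, O=S(=O)(c1ccccc1)N1OC1c1ccccc1
Why: Kinetic deprotonation at C6, the only enolisable α position, followed by Davis enolate hydroxylation; the oxidant should approach the face opposite the neighbouring isopropyl group and the cis C4 silyloxy group, placing the new hydroxyl trans to isopropyl.

Step 9
Reactants: 18 angelic acid, (Z)-2-methylbut-2-enoic acid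
Product: 19 (Z)-2-methylbut-2-en-1-ol
Conditions: LiAlH4, Et2O, 0 °C to rt; Fieser work-up
Reagents that add atoms: none
Why: Hydride reduction of the unsaturated acid to the allylic alcohol (1,2-reduction by LiAlH4), which does not touch the Z alkene.

Step 10
Reactants: 19 (Z)-2-methylbut-2-en-1-ol
Product: 20 [(2S,3R)-2,3-dimethyloxiran-2-yl]methanol
Conditions: Ti(OiPr)4 (10 mol %), L-(+)-diisopropyl tartrate (12 mol %), t-BuOOH, 4 Å MS, CH2Cl2, −20 °C
Reagents that add atoms: tert-butyl hydroperoxide, CC(C)(C)OO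
Why: Sharpless asymmetric epoxidation; the L-(+)-tartrate catalyst should deliver oxygen to the face that gives the (2S,3R) epoxy alcohol (the same sense as with nerol), and the syn addition keeps the two methyl groups trans.

Step 11
Reactants: 20 [(2S,3R)-2,3-dimethyloxiran-2-yl]methanol
Product: 21 (2R,3R)-2,3-dimethyloxirane-2-carboxylic acid (epoxyangelic acid)
Conditions: RuCl3·xH2O (2 mol %), NaIO4, MeCN/EtOAc/H2O, 0 °C to rt
Reagents that add atoms: water, O
Why: RuO4-catalysed oxidation of a primary epoxy alcohol to the glycidic acid, which leaves the epoxide and both stereocentres intact (the descriptor at C2 changes only through the priority rules).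

Step 12
Reactants: 17 (4R,5S,6S)-6-hydroxy ketone; 21 (2R,3R)-2,3-dimethyloxirane-2-carboxylic acid
Product: 23 (4R,5S,6S)-2-{[(tert-butyldimethylsilyl)oxy]methyl}-6-{[(2R,3R)-2,3-dimethyloxirane-2-carbonyl]oxy}-5-isopropyl-4-(triethylsilyloxy)cyclohex-2-en-1-one, via mixed anhydride 22 (not isolated)
Conditions: 2,4,6-trichlorobenzoyl chloride, Et3N, THF, rt; then 17, DMAP, toluene, rt
Reagents that add atoms: none
Why: Yamaguchi esterification, suited to a hindered secondary alcohol and a hindered acid; the acid has no α hydrogen to epimerise, and C6 sits in its stable trans arrangement.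

Step 13
Reactants: 23 C6 epoxyangelate, C4 triethylsilyl ether
Product: 24 (4R,5R,6S)-2-{[(tert-butyldimethylsilyl)oxy]methyl}-6-{[(2R,3R)-2,3-dimethyloxirane-2-carbonyl]oxy}-4-hydroxy-5-isopropylcyclohex-2-en-1-one
Conditions: PPTS (0.2 equiv), MeOH/CH2Cl2, 0 °C, monitored
Reagents that add atoms: none
Why: Acid-catalysed methanolysis of a silyl ether, selective because a triethylsilyl ether is far more acid-labile than a TBS ether, under conditions mild enough for the electron-poor epoxy ester.

Step 14
Reactants: 24 C4 alcohol; 18 angelic acid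
Product: 26 (4R,5R,6S)-4-(angeloyloxy)-2-{[(tert-butyldimethylsilyl)oxy]methyl}-6-{[(2R,3R)-2,3-dimethyloxirane-2-carbonyl]oxy}-5-isopropylcyclohex-2-en-1-one, via mixed anhydride 25 (not isolated)
Conditions: 18, 2,4,6-trichlorobenzoyl chloride, Et3N, toluene, rt, filtered; then 24, toluene, 70 °C (no DMAP)
Reagents that add atoms: none
Why: Yamaguchi-type angeloylation through the mixed anhydride without a nucleophilic catalyst, the standard way to acylate a secondary alcohol with angelic acid while avoiding addition–elimination isomerisation to the tiglate; C4 keeps its configuration since only the O–H bond reacts.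

Step 15
Reactants: 26 C7 TBS ether
Product: 27 (4R,5R,6S)-4-(angeloyloxy)-6-{[(2R,3R)-2,3-dimethyloxirane-2-carbonyl]oxy}-2-(hydroxymethyl)-5-isopropylcyclohex-2-en-1-one (target)
Conditions: HF·pyridine, pyridine, THF, 0 °C to rt
Reagents that add atoms: none
Why: Fluoride-mediated cleavage of a primary silyl ether under buffered, weakly acidic conditions that should leave the two esters, the epoxide and the α-acyloxy ketone alone and give no acyl migration.

**Compound list**

1 | furan-3-ylmethanol | OCc1ccoc1 | starting material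
2 | tert-butyl(furan-3-ylmethoxy)dimethylsilane | CC(C)(C)[Si](C)(C)OCc1ccoc1 | intermediate
3 | (3-{[(tert-butyldimethylsilyl)oxy]methyl}furan-2-yl)lithium | [Li]c1occc1CO[Si](C)(C)C(C)(C)C | intermediate
4 | dimethyl (3-{[(tert-butyldimethylsilyl)oxy]methyl}furan-2-yl)boronate | COB(OC)c1occc1CO[Si](C)(C)C(C)(C)C | intermediate
5 | 3-{[(tert-butyldimethylsilyl)oxy]methyl}furan-2(5H)-one | O=C1OCC=C1CO[Si](C)(C)C(C)(C)C | intermediate
6 | 3-{[(tert-butyldimethylsilyl)oxy]methyl}-2-(triethylsilyloxy)furan | CC[Si](CC)(CC)Oc1occc1CO[Si](C)(C)C(C)(C)C | intermediate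
7 | (E)-4-methylpent-2-enoic acid | CC(C)/C=C/C(=O)O | starting material
8 | oxazolidin-2-one | O=C1NCCO1 | starting material
9 | (E)-4-methylpent-2-enoic pivalic anhydride | CC(C)/C=C/C(=O)OC(=O)C(C)(C)C | intermediate
10 | (E)-3-(4-methylpent-2-enoyl)oxazolidin-2-one | CC(C)/C=C/C(=O)N1CCOC1=O | intermediate
11 | 3-{[3-exo-isopropyl-6-{[(tert-butyldimethylsilyl)oxy]methyl}-1-(triethylsilyloxy)-7-oxabicyclo[2.2.1]hept-5-en-2-endo-yl]carbonyl}oxazolidin-2-one | O1[C@@H]2C=C(CO[Si](C)(C)C(C)(C)C)[C@@]1(O[Si](CC)(CC)CC)[C@@H](C(=O)N3CCOC3=O)[C@@H]2C(C)C | intermediate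
12 | (4S,5S,6S)-2-{[(tert-butyldimethylsilyl)oxy]methyl}-5-isopropyl-6-(2-oxooxazolidine-3-carbonyl)-4-(triethylsilyloxy)cyclohex-2-en-1-one | CC[Si](CC)(CC)O[C@@H]1C=C(CO[Si](C)(C)C(C)(C)C)C(=O)[C@@H](C(=O)N2CCOC2=O)[C@@H]1C(C)C | intermediate
13 | prop-2-en-1-yl (1S,5S,6S)-3-{[(tert-butyldimethylsilyl)oxy]methyl}-6-isopropyl-2-oxo-5-(triethylsilyloxy)cyclohex-3-ene-1-carboxylate | CC[Si](CC)(CC)O[C@@H]1C=C(CO[Si](C)(C)C(C)(C)C)C(=O)[C@@H](C(=O)OCC=C)[C@@H]1C(C)C | intermediate
14 | (1S,5S,6S)-3-{[(tert-butyldimethylsilyl)oxy]methyl}-6-isopropyl-2-oxo-5-(triethylsilyloxy)cyclohex-3-ene-1-carboxylic acid | CC[Si](CC)(CC)O[C@@H]1C=C(CO[Si](C)(C)C(C)(C)C)C(=O)[C@@H](C(=O)O)[C@@H]1C(C)C | intermediate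
15 | (4S,5R)-2-{[(tert-butyldimethylsilyl)oxy]methyl}-5-isopropyl-4-(triethylsilyloxy)cyclohex-2-en-1-one | CC[Si](CC)(CC)O[C@@H]1C=C(CO[Si](C)(C)C(C)(C)C)C(=O)C[C@@H]1C(C)C | intermediate
16 | potassium cross-conjugated dienolate of 15 (C1 oxygen, C1=C6) | CC[Si](CC)(CC)O[C@@H]1C=C(CO[Si](C)(C)C(C)(C)C)C([O-])=C[C@@H]1C(C)C.[K+] | intermediate
17 | (4R,5S,6S)-2-{[(tert-butyldimethylsilyl)oxy]methyl}-6-hydroxy-5-isopropyl-4-(triethylsilyloxy)cyclohex-2-en-1-one | CC[Si](CC)(CC)O[C@@H]1C=C(CO[Si](C)(C)C(C)(C)C)C(=O)[C@@H](O)[C@@H]1C(C)C | intermediate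
18 | angelic acid, (Z)-2-methylbut-2-enoic acid | C/C=C(/C)C(=O)O | starting material
19 | (Z)-2-methylbut-2-en-1-ol | C/C=C(/C)CO | intermediate
20 | [(2S,3R)-2,3-dimethyloxiran-2-yl]methanol | OC[C@]1(C)O[C@@H]1C | intermediate
21 | (2R,3R)-2,3-dimethyloxirane-2-carboxylic acid | OC(=O)[C@]1(C)O[C@@H]1C | intermediate
22 | (2R,3R)-2,3-dimethyloxirane-2-carboxylic 2,4,6-trichlorobenzoic anhydride | O=C(OC(=O)c1c(Cl)cc(Cl)cc1Cl)[C@]1(C)O[C@@H]1C | intermediate
23 | (4R,5S,6S)-2-{[(tert-butyldimethylsilyl)oxy]methyl}-6-{[(2R,3R)-2,3-dimethyloxirane-2-carbonyl]oxy}-5-isopropyl-4-(triethylsilyloxy)cyclohex-2-en-1-one | CC[Si](CC)(CC)O[C@@H]1C=C(CO[Si](C)(C)C(C)(C)C)C(=O)[C@@H](OC(=O)[C@]2(C)O[C@@H]2C)[C@@H]1C(C)C | intermediate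
24 | (4R,5R,6S)-2-{[(tert-butyldimethylsilyl)oxy]methyl}-6-{[(2R,3R)-2,3-dimethyloxirane-2-carbonyl]oxy}-4-hydroxy-5-isopropylcyclohex-2-en-1-one | O[C@@H]1C=C(CO[Si](C)(C)C(C)(C)C)C(=O)[C@@H](OC(=O)[C@]2(C)O[C@@H]2C)[C@@H]1C(C)C | intermediate
25 | (Z)-2-methylbut-2-enoic 2,4,6-trichlorobenzoic anhydride | C/C=C(/C)C(=O)OC(=O)c1c(Cl)cc(Cl)cc1Cl | intermediate
26 | (4R,5R,6S)-4-(angeloyloxy)-2-{[(tert-butyldimethylsilyl)oxy]methyl}-6-{[(2R,3R)-2,3-dimethyloxirane-2-carbonyl]oxy}-5-isopropylcyclohex-2-en-1-one | C/C=C(/C)C(=O)O[C@@H]1C=C(CO[Si](C)(C)C(C)(C)C)C(=O)[C@@H](OC(=O)[C@]2(C)O[C@@H]2C)[C@@H]1C(C)C | intermediate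
27 | (4R,5R,6S)-4-(angeloyloxy)-6-{[(2R,3R)-2,3-dimethyloxirane-2-carbonyl]oxy}-2-(hydroxymethyl)-5-isopropylcyclohex-2-en-1-one | C/C=C(/C)C(=O)O[C@@H]1C=C(CO)C(=O)[C@@H](OC(=O)[C@]2(C)O[C@@H]2C)[C@@H]1C(C)C | target

**Step count.** Total: 15 steps. Longest linear sequence: 11 steps (1, 2, 3, 5, 6, 7, 8, 12, 13, 14, 15, from furan-3-ylmethanol).

**Steps most likely to fail**

Step 5. What may go wrong: the silyl group is lost from the zwitterionic adduct, or the C1–C6 bond of 11 breaks again, before the bridge opens, so that the reaction ends at conjugate addition; the hindered β-isopropyl group may also erode endo and facial control. Fallback: accept a two-stage course. From 6 and 10, the same catalyst with 1,1,1,3,3,3-hexafluoropropan-2-ol as proton source (the known asymmetric Mukaiyama–Michael mode) would give the butenolide 3-[(3R)-3-[(2S)-4-{[(tert-butyldimethylsilyl)oxy]methyl}-5-oxo-2,5-dihydrofuran-2-yl]-4-methylpentanoyl]oxazolidin-2-one F1. A titanium-mediated Dieckmann condensation (TiCl4, iPr2NEt, CH2Cl2, −78 to 0 °C), in which the chelated imide enolate attacks the lactone carbonyl and the ring oxygen leaves as the C4 alkoxide, would give (4S,5S,6S)-2-{[(tert-butyldimethylsilyl)oxy]methyl}-4-hydroxy-5-isopropyl-6-(2-oxooxazolidine-3-carbonyl)cyclohex-2-en-1-one F2. TESCl/imidazole would then return the route to 12.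

Step 6. What may go wrong: the β-dicarbonyl unit enolises or chelates so that the acyl exchange stalls, or the alcohol attacks the ring carbonyl of the oxazolidinone. Fallback: take the ketone out of play first. From 12, Luche reduction (NaBH4, CeCl3·7H2O, MeOH, −78 °C) would give the allylic alcohol 3-{[2-hydroxy-3-{[(tert-butyldimethylsilyl)oxy]methyl}-6-isopropyl-5-(triethylsilyloxy)cyclohex-3-en-1-yl]carbonyl}oxazolidin-2-one F3 (either C1 epimer serves). LiOH/H2O2 (THF/H2O, 0 °C), now with neither an enone nor an acidic C6–H present, would cleave the imide to the hydroxy acid 2-hydroxy-3-{[(tert-butyldimethylsilyl)oxy]methyl}-6-isopropyl-5-(triethylsilyloxy)cyclohex-3-ene-1-carboxylic acid F4. Dess–Martin periodinane (NaHCO3, CH2Cl2) would restore the enone, and the resulting β-keto acid 14 would lose CO2 to rejoin the route at 15.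

Step 14. What may go wrong: the activated angelate isomerises from Z to E (tiglate formation) during slow acylation of the hindered allylic alcohol. Fallback: form the ester bond first and build the Z alkene afterwards. From 24, carbodiimide coupling (EDC·HCl, DMAP, CH2Cl2) with 2-[bis(2,2,2-trifluoroethoxy)phosphoryl]propanoic acid would give the phosphonate ester (4R,5R,6S)-4-({2-[bis(2,2,2-trifluoroethoxy)phosphoryl]propanoyl}oxy) analogue of 26, F5. Its phosphonate C–H is far more acidic than the ketone α-hydrogen, so Still–Gennari olefination with acetaldehyde (KN(SiMe3)2, 18-crown-6, THF, −78 °C) should give the Z-configured 2-methylbut-2-enoate and rejoin the route at 26.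

**Further compounds**

F1 | step 5 | 3-[(3R)-3-[(2S)-4-{[(tert-butyldimethylsilyl)oxy]methyl}-5-oxo-2,5-dihydrofuran-2-yl]-4-methylpentanoyl]oxazolidin-2-one | O=C1O[C@@H]([C@@H](C(C)C)CC(=O)N2CCOC2=O)C=C1CO[Si](C)(C)C(C)(C)C
F2 | step 5 | (4S,5S,6S)-2-{[(tert-butyldimethylsilyl)oxy]methyl}-4-hydroxy-5-isopropyl-6-(2-oxooxazolidine-3-carbonyl)cyclohex-2-en-1-one | O[C@@H]1C=C(CO[Si](C)(C)C(C)(C)C)C(=O)[C@@H](C(=O)N2CCOC2=O)[C@@H]1C(C)C
F3 | step 6 | 3-{[2-hydroxy-3-{[(tert-butyldimethylsilyl)oxy]methyl}-6-isopropyl-5-(triethylsilyloxy)cyclohex-3-en-1-yl]carbonyl}oxazolidin-2-one (C1 epimers; other centres as in 12) | CC[Si](CC)(CC)O[C@@H]1C=C(CO[Si](C)(C)C(C)(C)C)C(O)[C@@H](C(=O)N2CCOC2=O)[C@@H]1C(C)C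
F4 | step 6 | 2-hydroxy-3-{[(tert-butyldimethylsilyl)oxy]methyl}-6-isopropyl-5-(triethylsilyloxy)cyclohex-3-ene-1-carboxylic acid (C2 epimers; other centres as in 12) | CC[Si](CC)(CC)O[C@@H]1C=C(CO[Si](C)(C)C(C)(C)C)C(O)[C@@H](C(=O)O)[C@@H]1C(C)C
F5 | step 14 | (4R,5R,6S)-4-({2-[bis(2,2,2-trifluoroethoxy)phosphoryl]propanoyl}oxy)-2-{[(tert-butyldimethylsilyl)oxy]methyl}-6-{[(2R,3R)-2,3-dimethyloxirane-2-carbonyl]oxy}-5-isopropylcyclohex-2-en-1-one | CC(C(=O)O[C@@H]1C=C(CO[Si](C)(C)C(C)(C)C)C(=O)[C@@H](OC(=O)[C@]2(C)O[C@@H]2C)[C@@H]1C(C)C)P(=O)(OCC(F)(F)F)OCC(F)(F)F
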